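The route rests on a (4+3) annulation that inserts the oxygenated C7–C8–C9 unit between the two quaternary carbons C6 and C10 of the seven-membered ring (C4–C5–C6–C7–C8–C9–C10). A β-silyl ester carried on a methylcyclohexene ketal is at once an ester enolate (nucleophilic at C6) and an allylsilane (nucleophilic at C10). In one flask it takes up 3,3-bis(benzyloxy)propanal by aldol addition at the aldehyde end and Hosomi–Sakurai closure at the acetal end. Silicon at C5 relays one configuration to both quaternary centres and leaves the C4=C5 alkene, through which the cyclobutane bond C5–C11 is later closed by enolate alkylation.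

Key step: step 8

Remark (numbering): atoms carry longipinane numbers throughout: C1 ketone carbon, C2=C3 (C3 bears methyl C12), C4, C5, C6 (bears methyl C14 and CH2O C15), C7, C8, C9, C10 (bears methyl C13), C11. The cyclobutane is C4–C5–C11–C10. The bicyclic precursors lack the C5–C11 bond.

Remark (assumption): compound 1 is used as the racemate because its only stereocentre is destroyed in step 1; absolute configuration is introduced in step 5. Compound 7 is drawn as the epimer expected from protonation anti to silicon; its C2 centre is erased in step 8.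

Remark (assumption): angelic anhydride (34) is taken as a commercial reagent.

Step 1
Reactants: 1 Hagemann's ester (ethyl 2-methyl-4-oxocyclohex-2-ene-1-carboxylate, racemic)
Product: 2 ethyl 7-methyl-1,4-dioxaspiro[4.5]dec-7-ene-8-carboxylate
Conditions: ethylene glycol, TsOH (cat.), benzene, reflux, Dean–Stark trap
Reagents that add atoms: ethylene glycol, OCCO
Why: Acid-catalysed ketalisation of the enone should move the double bond into conjugation with the ester, which removes the only stereocentre and places the alkene at C4=C10.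

Step 2
Reactants: 2 ketal ester
Product: 3 (7-methyl-1,4-dioxaspiro[4.5]dec-7-en-8-yl)methanol
Conditions: i-Bu2AlH, CH2Cl2, −78 °C
Reagents that add atoms: none
Why: Hydride reduction of a conjugated ester with i-Bu2AlH should stop cleanly at the allylic alcohol and leave the ketal untouched.

Step 3
Reactants: 3 allylic alcohol
Product: 4 7-methyl-1,4-dioxaspiro[4.5]dec-7-ene-8-carbaldehyde
Conditions: MnO2, CH2Cl2, 23 °C
Reagents that add atoms: none
Why: MnO2 oxidises allylic alcohols selectively to enals under neutral conditions that spare the ketal.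

Step 4
Reactants: 4 enal; 5 triethyl 2-phosphonopropionate
Product: 6 ethyl (E)-2-methyl-3-(7-methyl-1,4-dioxaspiro[4.5]dec-7-en-8-yl)prop-2-enoate
Conditions: NaH, THF, 0 → 23 °C
Reagents that add atoms: none
Why: Horner–Wadsworth–Emmons olefination with an α-methyl phosphonoacetate should give the (E)-trisubstituted enoate, which supplies C5, C6, C14 and C15.

Step 5
Reactants: 6 dienoate
Product: 7 ethyl (2S,3R)-3-[dimethyl(phenyl)silyl]-2-methyl-3-(7-methyl-1,4-dioxaspiro[4.5]dec-7-en-8-yl)propanoate
Conditions: CuCl (5 mol %), chiral imidazolinium salt (N-heterocyclic carbene precursor), NaOt-Bu, PhMe2Si–Bpin, THF, −50 °C; MeOH quench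
Reagents that add atoms: (dimethylphenylsilyl)boronic acid pinacol ester, CC1(C)OB(OC1(C)C)[Si](C)(C)c1ccccc1
Why: Copper-catalysed enantioselective conjugate silyl addition should place silicon at the β-carbon (C5), 1,6-addition being blocked by the fully substituted δ-carbon C10, and the chiral carbene ligand is chosen to give the 3R centre.

Step 6
Reactants: 8 3-butenal diethyl acetal (4,4-diethoxybut-1-ene)
Product: 9 4,4-bis(benzyloxy)but-1-ene
Conditions: BnOH, PPTS (cat.), toluene, 110 °C, distillation of EtOH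
Reagents that add atoms: benzyl alcohol, OCc1ccccc1
Why: Acid-catalysed transacetalisation is driven to the dibenzyl acetal by removal of ethanol.

Step 7
Reactants: 9 dibenzyl acetal alkene
Product: 10 3,3-bis(benzyloxy)propanal
Conditions: O3, CH2Cl2, −78 °C; then PPh3
Reagents that add atoms: ozone, [O-][O+]=O
Why: Ozonolysis with reductive work-up cleaves the terminal alkene to the aldehyde without touching the acetal, giving a malondialdehyde equivalent with two differentiated electrophilic ends.

Step 8
Reactants: 7 β-silyl ester; 10 3,3-bis(benzyloxy)propanal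
Product: 15 bicyclic hydroxy ester, via lithium enolate 11 (not isolated), via lithium aldolate 12 (not isolated), via silylated aldol acetal 13 (not isolated), via cyclised trimethylsilyl ether 14 (not isolated)
Conditions: LiN(i-Pr)2, THF, −78 °C; 10, −78 °C; Me3SiCl; then CH2Cl2, Me3SiOTf (cat.), 2,6-di-tert-butyl-4-methylpyridine, −78 → −30 °C; K2CO3, MeOH work-up
Reagents that add atoms: none
Why: LiN(i-Pr)2 gives ester enolate 11, which adds to the aldehyde of 10 through a closed Zimmerman–Traxler transition state on the face anti to the C5–Si bond and forms C6–C7; after O-silylation, Me3SiOTf ionises the acyclic dibenzyl acetal to a benzyloxocarbenium ion at C9, which C10 of the allylsilane captures in an anti-SE2′ Hosomi–Sakurai cyclisation that forms C9–C10 and releases silicon as the C4=C5 alkene. The closest known reactions are aldol additions of β-silyl ester enolates and acetal-initiated intramolecular allylsilane cyclisations, joined here as a (4+3) annulation of a 1,4-bis-nucleophile with a 1,3-bis-electrophile. The seven-membered ring closes with the oxocarbenium C=O+ exocyclic and the allylsilane π-bond endocyclic, which requires C6 to lie in the alkene plane so that the new C4=C5 bond is cis within the ring. C6 is set by attack anti to silicon, C7 by the chair transition state of the enolate that carries its methyl group cis to O–Li (C7–O cis to the C6 methyl), C10 by attack anti to the departing silicon (C10 methyl cis to the C6 methyl), and C9 by a synclinal arrangement of C=O+ and the π-bond (C9–O trans to C7–O). The step needs the acyclic acetal to ionise faster than the dioxolane and the ring closure to outrun protodesilylation; low temperature, catalytic silyl triflate and a hindered pyridine base favour the first, and the tether favours the second.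

Step 9
Reactants: 15 bicyclic hydroxy ester
Product: 16 bicyclic 7,15-diol
Conditions: LiAlH4, THF, 0 °C
Reagents that add atoms: none
Why: Hydride reduction of the neopentyl ester to the primary alcohol removes a carbonyl that would otherwise be attacked by the C11 enolate in step 17.

Step 10
Reactants: 16 bicyclic 7,15-diol
Product: 17 15-O-benzyl ether with free 7-OH
Conditions: Ag2O, BnBr, CH2Cl2, 23 °C
Reagents that add atoms: benzyl bromide, BrCc1ccccc1
Why: Silver-oxide-mediated Williamson etherification should benzylate the primary C15 hydroxyl in preference to the secondary C7 hydroxyl, which lies next to the quaternary C6.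

Step 11
Reactants: 17 15-O-benzyl ether
Product: 20 bicyclic 5,7-diol, via dimethylsilyl ether 18 (not isolated), via oxasilolane 19 (not isolated)
Conditions: (HMe2Si)2NH, 60 °C; Pt2[(CH2=CHSiMe2)2O]3 (Karstedt catalyst, cat.), toluene, 60 °C; then KF, KHCO3, 30% H2O2, THF/MeOH, 40 °C
Reagents that add atoms: hydrogen peroxide, OO
Why: Platinum-catalysed intramolecular hydrosilylation through the C7–O–Si tether should deliver Si to C5 and H to C4 on the face of the C7 oxygen, and Tamao–Fleming oxidation with retention then gives the 5-OH cis to 7-OH and the cis ring fusion (H-4 cis to the C10 methyl).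

Step 12
Reactants: 20 bicyclic 5,7-diol
Product: 21 7-O-TBS ether with free 5-OH
Conditions: TBSOTf (1.05 equiv), 2,6-lutidine, CH2Cl2, −78 °C
Reagents that add atoms: tert-butyldimethylsilyl triflate, CC(C)(C)[Si](C)(C)OS(=O)(=O)C(F)(F)F
Why: Silylation with a bulky silyl triflate should select the C7 hydroxyl, because the C5 hydroxyl is flanked by the quaternary C6 and the ring-fusion carbon C4.

Step 13
Reactants: 21 7-O-TBS ether
Product: 22 hydroxy ketone
Conditions: PPTS, acetone/H2O, 55 °C
Reagents that add atoms: water, O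
Why: Mild acid-catalysed hydrolysis removes the dioxolane and unveils the C1 ketone while the hindered secondary silyl ether and the benzyl ethers should persist.

Step 14
Reactants: 22 hydroxy ketone
Product: 24 enone with 5-O-trimethylsilyl ether, via bis(trimethylsilyl) derivative 23 (not isolated)
Conditions: Me3SiOTf, Et3N, CH2Cl2, 0 °C; then Pd(OAc)2, MeCN, 23 °C
Reagents that add atoms: trimethylsilyl triflate, C[Si](C)(C)OS(=O)(=O)C(F)(F)F
Why: Soft enolisation forms the silyl enol ether towards C2, away from the neopentyl C11, and also caps the 5-OH; Saegusa oxidation then gives the C2=C3 enone that blocks C2 as an enolate site.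

Step 15
Reactants: 24 enone with 5-O-trimethylsilyl ether
Product: 27 3-methyl enone with free 5-OH, via silyl enol ether 25 (not isolated), via silylated methyl enone 26 (not isolated)
Conditions: Me2CuLi (from MeLi and CuI), Me3SiCl, THF, −78 °C; then Pd(OAc)2, MeCN, 23 °C; then 1 M HCl, THF
Reagents that add atoms: lithium dimethylcuprate, [Li+].C[Cu-]C
Why: Cuprate conjugate addition with in situ silylation puts the C12 methyl on C3, Saegusa oxidation of the resulting enol ether restores the C2=C3 bond and erases the transient C3 stereocentre, and dilute acid frees the 5-OH.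

Step 16
Reactants: 27 3-methyl enone with free 5-OH
Product: 28 C5 mesylate
Conditions: MsCl, Et3N, DMAP (cat.), CH2Cl2, 0 °C
Reagents that add atoms: methanesulfonyl chloride, CS(=O)(=O)Cl
Why: Mesylation through the sulfene tolerates the hindered secondary alcohol and keeps its configuration, which places the leaving group anti to C11.

Step 17
Reactants: 28 C5 mesylate
Product: 30 protected tricyclic enone, via potassium enolate 29 (not isolated)
Conditions: KN(SiMe3)2, THF, −78 → 23 °C
Reagents that add atoms: none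
Why: Kinetic α′-deprotonation of the 3-methyl enone gives the C11 enolate, which displaces the C5 mesylate with inversion (4-exo-tet enolate alkylation) to close the cyclobutane and set C5 and C11; elimination is disfavoured because C6 is quaternary and H-4 is syn to the leaving group.

Step 18
Reactants: 30 protected tricyclic enone
Product: 31 7,9,15-trihydroxylongipin-2-en-1-one (triol)
Conditions: BCl3, C6HMe5, CH2Cl2, −78 → 0 °C; then MeOH, 23 °C
Reagents that add atoms: none
Why: BCl3 with pentamethylbenzene as cation scavenger cleaves both benzyl ethers without reducing the enone, and the methanolic HCl formed on quenching should remove the silyl ether.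

Step 19
Reactants: 31 triol; 32 angelic acid ((Z)-2-methylbut-2-enoic acid)
Product: 33 15-O-angeloyl-7,9-dihydroxylongipin-2-en-1-one (15-monoangelate)
Conditions: 32 (1.1 equiv), 2,4,6-trichlorobenzoyl chloride, Et3N, toluene, 23 °C; then 31, toluene, 45 °C
Reagents that add atoms: none
Why: Acylation by the preformed mixed anhydride without a nucleophilic amine catalyst (Yamaguchi-type esterification) should esterify only the primary C15 hydroxyl, since each secondary hydroxyl is flanked by a quaternary carbon, and should keep the Z geometry of the angelate; an acyl shift to O7 would be harmless because step 20 esterifies every remaining hydroxyl.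

Step 20
Reactants: 33 15-monoangelate; 34 angelic anhydride ((Z)-2-methylbut-2-enoic anhydride)
Product: 36 CNP0266467.1 (7,9,15-tris(angeloyloxy)longipin-2-en-1-one), via lithium dialkoxide 35 (not isolated)
Conditions: LiN(SiMe3)2 (2.0 equiv), THF, −78 °C; then 34 (3 equiv), −78 → 0 °C; aq. NH4Cl
Reagents that add atoms: none
Why: The lithium alkoxides of the two hindered secondary hydroxyls should be acylated by angelic anhydride at low temperature without Z to E isomerisation (alkoxide acylation), the two equivalents of base being consumed by the hydroxyls before the γ-methyl of the enone can be deprotonated; the anhydride is used in excess because each molecule delivers one acyl group and releases one angelate.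

Compound list
1 | Hagemann's ester, ethyl 2-methyl-4-oxocyclohex-2-ene-1-carboxylate (racemic) | CCOC(=O)C1CCC(=O)C=C1C | starting material
2 | ethyl 7-methyl-1,4-dioxaspiro[4.5]dec-7-ene-8-carboxylate | CCOC(=O)C1=C(C)CC2(OCCO2)CC1 | intermediate
3 | (7-methyl-1,4-dioxaspiro[4.5]dec-7-en-8-yl)methanol | OCC1=C(C)CC2(OCCO2)CC1 | intermediate
4 | 7-methyl-1,4-dioxaspiro[4.5]dec-7-ene-8-carbaldehyde | O=CC1=C(C)CC2(OCCO2)CC1 | intermediate
5 | triethyl 2-phosphonopropionate | CCOC(=O)C(C)P(=O)(OCC)OCC | starting material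
6 | ethyl (E)-2-methyl-3-(7-methyl-1,4-dioxaspiro[4.5]dec-7-en-8-yl)prop-2-enoate | CCOC(=O)/C(C)=C/C1=C(C)CC2(OCCO2)CC1 | intermediate
7 | ethyl (2S,3R)-3-[dimethyl(phenyl)silyl]-2-methyl-3-(7-methyl-1,4-dioxaspiro[4.5]dec-7-en-8-yl)propanoate | CCOC(=O)[C@H](C)[C@@H]([Si](C)(C)c1ccccc1)C1=C(C)CC2(OCCO2)CC1 | intermediate
8 | 3-butenal diethyl acetal (4,4-diethoxybut-1-ene) | C=CCC(OCC)OCC | starting material
9 | 4,4-bis(benzyloxy)but-1-ene | C=CCC(OCc1ccccc1)OCc1ccccc1 | intermediate
10 | 3,3-bis(benzyloxy)propanal | O=CCC(OCc1ccccc1)OCc1ccccc1 | intermediate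
11 | lithium enolate of 7 (methyl cis to O–Li) | [Li]O/C(OCC)=C(\C)[C@@H]([Si](C)(C)c1ccccc1)C1=C(C)CC2(OCCO2)CC1 | intermediate (not isolated)
12 | lithium aldolate (C6–C7 formed; C7–O anti to silicon-bearing C5 substituent as described) | CCOC(=O)[C@@](C)([C@H](O[Li])CC(OCc1ccccc1)OCc1ccccc1)[C@@H]([Si](C)(C)c1ccccc1)C1=C(C)CC2(OCCO2)CC1 | intermediate (not isolated)
13 | O-trimethylsilyl aldol dibenzyl acetal | CCOC(=O)[C@@](C)([C@H](O[Si](C)(C)C)CC(OCc1ccccc1)OCc1ccccc1)[C@@H]([Si](C)(C)c1ccccc1)C1=C(C)CC2(OCCO2)CC1 | intermediate (not isolated)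
14 | cyclised trimethylsilyl ether of 15 | CCOC(=O)[C@]1(C)C=C2CCC3(OCCO3)C[C@]2(C)[C@H](OCc4ccccc4)C[C@H]1O[Si](C)(C)C | intermediate (not isolated)
15 | bicyclic hydroxy ester: ethyl 9-benzyloxy-1,1-ethylenedioxy-7-hydroxy-6,10-dimethylbicyclo[5.4.0]undec-4-ene-6-carboxylate (longipinane numbering; 7-OH, 6-Me and 10-Me on one face, CO2Et and 9-OBn on the other) | CCOC(=O)[C@]1(C)C=C2CCC3(OCCO3)C[C@]2(C)[C@H](OCc4ccccc4)C[C@H]1O | intermediate
16 | bicyclic 7,15-diol (ester of 15 reduced to CH2OH) | OC[C@]1(C)C=C2CCC3(OCCO3)C[C@]2(C)[C@H](OCc4ccccc4)C[C@H]1O | intermediate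
17 | 9,15-di-O-benzyl ether with free 7-OH | c5ccccc5COC[C@]1(C)C=C2CCC3(OCCO3)C[C@]2(C)[C@H](OCc4ccccc4)C[C@H]1O | intermediate
18 | 7-O-dimethylsilyl ether of 17 | c5ccccc5COC[C@]1(C)C=C2CCC3(OCCO3)C[C@]2(C)[C@H](OCc4ccccc4)C[C@H]1O[SiH](C)C | intermediate (not isolated)
19 | oxasilolane (Si on C5, H on C4, both on the face of the C7 oxygen) | c5ccccc5COC[C@]1(C)[C@@H]6[C@@H]2CCC3(OCCO3)C[C@]2(C)[C@H](OCc4ccccc4)C[C@H]1O[Si]6(C)C | intermediate (not isolated)
20 | cis-fused 5,7-diol (5-OH cis to 7-OH; H-4 cis to 10-Me) | c5ccccc5COC[C@]1(C)[C@@H](O)[C@@H]2CCC3(OCCO3)C[C@]2(C)[C@H](OCc4ccccc4)C[C@H]1O | intermediate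
21 | 7-O-TBS ether with free 5-OH | c5ccccc5COC[C@]1(C)[C@@H](O)[C@@H]2CCC3(OCCO3)C[C@]2(C)[C@H](OCc4ccccc4)C[C@H]1O[Si](C)(C)C(C)(C)C | intermediate
22 | C1 ketone with free 5-OH | c5ccccc5COC[C@]1(C)[C@@H](O)[C@@H]2CCC(=O)C[C@]2(C)[C@H](OCc4ccccc4)C[C@H]1O[Si](C)(C)C(C)(C)C | intermediate
23 | C1–C2 trimethylsilyl enol ether with 5-O-trimethylsilyl ether | c5ccccc5COC[C@]1(C)[C@@H](O[Si](C)(C)C)[C@@H]2CC=C(O[Si](C)(C)C)C[C@]2(C)[C@H](OCc4ccccc4)C[C@H]1O[Si](C)(C)C(C)(C)C | intermediate (not isolated)
24 | C2=C3 enone with 5-O-trimethylsilyl ether | c5ccccc5COC[C@]1(C)[C@@H](O[Si](C)(C)C)[C@@H]2C=CC(=O)C[C@]2(C)[C@H](OCc4ccccc4)C[C@H]1O[Si](C)(C)C(C)(C)C | intermediate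
25 | 3-methyl C1–C2 silyl enol ether (C3 configuration not relevant, removed in the same step) | c5ccccc5COC[C@]1(C)[C@@H](O[Si](C)(C)C)[C@@H]2C(C)C=C(O[Si](C)(C)C)C[C@]2(C)[C@H](OCc4ccccc4)C[C@H]1O[Si](C)(C)C(C)(C)C | intermediate (not isolated)
26 | 3-methyl enone with 5-O-trimethylsilyl ether | c5ccccc5COC[C@]1(C)[C@@H](O[Si](C)(C)C)[C@@H]2C(C)=CC(=O)C[C@]2(C)[C@H](OCc4ccccc4)C[C@H]1O[Si](C)(C)C(C)(C)C | intermediate (not isolated)
27 | 3-methyl enone with free 5-OH | c5ccccc5COC[C@]1(C)[C@@H](O)[C@@H]2C(C)=CC(=O)C[C@]2(C)[C@H](OCc4ccccc4)C[C@H]1O[Si](C)(C)C(C)(C)C | intermediate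
28 | C5 mesylate | c5ccccc5COC[C@]1(C)[C@@H](OS(C)(=O)=O)[C@@H]2C(C)=CC(=O)C[C@]2(C)[C@H](OCc4ccccc4)C[C@H]1O[Si](C)(C)C(C)(C)C | intermediate
29 | potassium C1–C11 enolate of 28 | c5ccccc5COC[C@]1(C)[C@@H](OS(C)(=O)=O)[C@@H]2C(C)=CC(O[K])=C[C@]2(C)[C@H](OCc4ccccc4)C[C@H]1O[Si](C)(C)C(C)(C)C | intermediate (not isolated)
30 | 9,15-di-O-benzyl-7-O-TBS-7,9,15-trihydroxylongipin-2-en-1-one | c5ccccc5COC[C@]1(C)[C@@H]2[C@H]3C(=O)C=C(C)[C@@H]2[C@@]3(C)[C@H](OCc4ccccc4)C[C@H]1O[Si](C)(C)C(C)(C)C | intermediate
31 | 7,9,15-trihydroxylongipin-2-en-1-one | OC[C@]1(C)[C@@H]2[C@H]3C(=O)C=C(C)[C@@H]2[C@@]3(C)[C@H](O)C[C@H]1O | intermediate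
32 | angelic acid, (Z)-2-methylbut-2-enoic acid | C/C=C(/C)C(=O)O | starting material
33 | 15-O-angeloyl-7,9-dihydroxylongipin-2-en-1-one (15-monoangelate) | C/C=C(/C)C(=O)OC[C@]1(C)[C@@H]2[C@H]3C(=O)C=C(C)[C@@H]2[C@@]3(C)[C@H](O)C[C@H]1O | intermediate
34 | angelic anhydride, (Z)-2-methylbut-2-enoic anhydride | C/C=C(/C)C(=O)OC(=O)/C(C)=C\C | starting material
35 | lithium 7,9-dialkoxide of 33 | C/C=C(/C)C(=O)OC[C@]1(C)[C@@H]2[C@H]3C(=O)C=C(C)[C@@H]2[C@@]3(C)[C@H](O[Li])C[C@H]1O[Li] | intermediate (not isolated)
36 | CNP0266467.1, 7,9,15-tris(angeloyloxy)longipin-2-en-1-one | C/C=C(/C)C(=O)OC[C@]1(C)[C@@H]2[C@H]3C(=O)C=C(C)[C@@H]2[C@@]3(C)[C@H](OC(=O)/C(C)=C\C)C[C@H]1OC(=O)/C(C)=C\C | target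

Total step count: 20. Longest linear sequence: 18 steps (steps 1–5 and 8–20); steps 6–7 make fragment 10.

Steps most likely to fail

Step 8 (key step). The ring closure has to pass through a conformer with 1,3-allylic strain between C6 and the C10 methyl, so ionisation of the ring dioxolane or protodesilylation of the allylsilane may outrun it. Silyl migration from C5 to the C7 alkoxide and loss of benzyl alcohol from 10 by the enolate are further loss channels. The fallback sets out from 7 and 10 and comes back at 15. The two bonds are made in separate flasks and the ring is closed on a free aldehyde. The aldolate is trapped with TBSOTf and isolated as the silyl ether aldol acetal F1. The acyclic acetal alone is cleaved (Et3SiOTf, 2,4,6-collidine, then water) to the aldehyde F2. SnCl4 at −78 °C effects the intramolecular Hosomi–Sakurai addition to the cyclised C9 alcohol F3. Benzylation (NaH, BnBr) gives the benzyl ether F4, and HF·pyridine removes the silyl ether to give 15.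

Step 17. Substitution at the neopentyl-type C5 may be slow, so that the enolate equilibrates to the extended dienolate, the mesylate methyl is deprotonated, or the C4–C10 bond fragments. The fallback sets out from 20 and comes back at 31. The 5,7-diol is converted into a doubly activated, conformationally locked electrophile, which also avoids the selective silylation. SOCl2/Et3N and then RuCl3 (cat.)/NaIO4 give the cyclic sulfate F5. PPTS in aqueous acetone gives the ketone F6. Me3SiOTf/Et3N and then Pd(OAc)2 give the enone F7. LiN(i-Pr)2 opens the sulfate at C5 from C11, and dilute H2SO4 hydrolyses the C7 sulfate to the tricyclic hydroxy enone F8. Me2CuLi/Me3SiCl and then Pd(OAc)2 install the C3 methyl to give the tricyclic methyl enone F9. BCl3/C6HMe5 gives 31.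

Step 11. Hydrosilylation of a trisubstituted alkene flanked by two quaternary carbons may be slow, and platinum hydride may move the alkene into the six-membered ring. The fallback sets out from 17 and comes back at 20 by phosphinite-directed hydroboration. Ph2PCl/Et3N gives the phosphinite F10. [Rh(cod)Cl]2 with catecholborane delivers boron to C5 from the face of the C7 oxygen, and H2O2/NaOH oxidises boron and phosphorus to the hydroxy phosphinate F11. KOH in methanol cleaves the phosphinate to 20.

Further compounds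
F1 | step 8 | 7-O-TBS aldol dibenzyl acetal | CCOC(=O)[C@@](C)([C@H](O[Si](C)(C)C(C)(C)C)CC(OCc1ccccc1)OCc1ccccc1)[C@@H]([Si](C)(C)c1ccccc1)C1=C(C)CC2(OCCO2)CC1
F2 | step 8 | 7-O-TBS aldol aldehyde | CCOC(=O)[C@@](C)([C@H](O[Si](C)(C)C(C)(C)C)CC=O)[C@@H]([Si](C)(C)c1ccccc1)C1=C(C)CC2(OCCO2)CC1
F3 | step 8 | cyclised C9 alcohol with 7-O-TBS ether | CCOC(=O)[C@]1(C)C=C2CCC3(OCCO3)C[C@]2(C)[C@H](O)C[C@H]1O[Si](C)(C)C(C)(C)C
F4 | step 8 | cyclised C9 benzyl ether with 7-O-TBS ether | CCOC(=O)[C@]1(C)C=C2CCC3(OCCO3)C[C@]2(C)[C@H](OCc4ccccc4)C[C@H]1O[Si](C)(C)C(C)(C)C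
F5 | step 17 | 5,7-cyclic sulfate of 20 | c5ccccc5COC[C@]1(C)[C@@H]6[C@@H]2CCC3(OCCO3)C[C@]2(C)[C@H](OCc4ccccc4)C[C@H]1OS(=O)(=O)O6
F6 | step 17 | cyclic sulfate ketone | c5ccccc5COC[C@]1(C)[C@@H]6[C@@H]2CCC(=O)C[C@]2(C)[C@H](OCc4ccccc4)C[C@H]1OS(=O)(=O)O6
F7 | step 17 | cyclic sulfate enone | c5ccccc5COC[C@]1(C)[C@@H]6[C@@H]2C=CC(=O)C[C@]2(C)[C@H](OCc4ccccc4)C[C@H]1OS(=O)(=O)O6
F8 | step 17 | 9,15-di-O-benzyl-7-hydroxy-12-norlongipin-2-en-1-one | c5ccccc5COC[C@]1(C)[C@@H]2[C@H]3C(=O)C=C[C@@H]2[C@@]3(C)[C@H](OCc4ccccc4)C[C@H]1O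
F9 | step 17 | 9,15-di-O-benzyl-7-hydroxylongipin-2-en-1-one | c5ccccc5COC[C@]1(C)[C@@H]2[C@H]3C(=O)C=C(C)[C@@H]2[C@@]3(C)[C@H](OCc4ccccc4)C[C@H]1O
F10 | step 11 | 7-O-diphenylphosphinite of 17 | c5ccccc5COC[C@]1(C)C=C2CCC3(OCCO3)C[C@]2(C)[C@H](OCc4ccccc4)C[C@H]1OP(c6ccccc6)c7ccccc7
F11 | step 11 | 5-hydroxy 7-O-diphenylphosphinate | c5ccccc5COC[C@]1(C)[C@@H](O)[C@@H]2CCC3(OCCO3)C[C@]2(C)[C@H](OCc4ccccc4)C[C@H]1OP(=O)(c6ccccc6)c7ccccc7
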